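**Plan**
- First cut: C6–C1′, from ring carbon C6 of the 2-pyrone to the allylic CH2. This gives the bare heterocycle 3,4-dimethoxy-5-methyl-2-pyrone (C6–H) and an (E)-allylic bromide.
- Pyrone half: cut 4-O–CH3, then O1–C2 and C5–C6 (C6 and O1 come from methyl formate), then C3–C4 (methyl methoxyacetate plus propionyl chloride). Chain half: cut C1′–C2′ (formaldehyde), C3′–CH3 (Me3Al) and the alkyne–alkyl bond.
- Enabling feature: C3, C4 and C5 of the pyrone ring carry OMe, OMe and CH3, so C6–H is the only ring C–H. It is an sp2 C–H next to the acyloxy-type ring oxygen O1. The C5–CH3 is cross-conjugated to the C2 carbonyl and is not acidified. The unfunctionalised ring can therefore be metalated at C6 as a masked acyl anion.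
- Forward order: the pyrone ring is closed in step 2 and methylated in step 3, and the chain is built in steps 4 to 6. The halves meet in the last step, with no protecting group and no halogen, tin or boron handle on the ring.
- Stereochemistry: the only element, the E C2′=C3′ double bond, comes from syn methylalumination of a terminal alkyne (step 5). It is carried unchanged through bromination and coupling.

Key step: step 7

Assumption: 7, LiC≡CH·H2NCH2CH2NH2 and the THF solution of TMPZnCl·LiCl [(2,2,6,6-tetramethylpiperidin-1-yl)zinc chloride–lithium chloride] are taken as purchased. O1 and C2–C6 denote the pyrone ring; C1′–C9′ denote the side chain.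

Step 1
Reactants: 1 methyl methoxyacetate; 2 propionyl chloride
Product: 3 methyl 2-methoxy-3-oxopentanoate (racemic, configurationally labile)
Conditions: 1 (2 equiv), LiN(iPr)2 (2 equiv), THF, −78 °C; 2 (1 equiv); aq HCl
Reagents that add atoms: none
Why: Crossed Claisen-type C-acylation of a preformed lithium ester enolate by an acid chloride, in which the second equivalent of enolate takes up the acidic proton of 3; the new stereocentre is labile and disappears in step 2.

Step 2
Reactants: 3 methyl 2-methoxy-3-oxopentanoate
Product: 5 4-hydroxy-3-methoxy-5-methyl-2H-pyran-2-one, via formyl keto ester 4 (not isolated)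
Conditions: LiN(iPr)2 (2.2 equiv), THF, −78 → 0 °C; HCO2Me, −78 → 0 °C; aq HCl; crude 4, p-TsOH (cat.), PhMe, 80 °C
Reagents that add atoms: methyl formate COC=O
Why: γ-Acylation of a β-keto ester dianion (Claisen formylation at the more reactive CH2 carbanion), after which the enol of the new aldehyde lactonises onto the methyl ester to give the stabilised 4-hydroxy-2-pyrone and erase both labile stereocentres.

Step 3
Reactants: 5 4-hydroxy-3-methoxy-5-methyl-2H-pyran-2-one
Product: 6 3,4-dimethoxy-5-methyl-2H-pyran-2-one
Conditions: Me2SO4, K2CO3, acetone, reflux
Reagents that add atoms: dimethyl sulfate COS(=O)(=O)OC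
Why: O-Alkylation of the ambident pyronate with K2CO3 and Me2SO4, the conditions known to favour the 4-methoxy-2-pyrone; any isomeric 2-methoxy-4-pyrone should be removable by chromatography.

Step 4
Reactants: 7 (6-bromohexyl)benzene
Product: 8 oct-7-yn-1-ylbenzene
Conditions: LiC≡CH·H2NCH2CH2NH2, DMSO, 0 °C → rt
Reagents that add atoms: lithium acetylide ethylenediamine complex [Li]C#C.NCCN
Why: SN2 alkylation of lithium acetylide by an unhindered primary bromide in a dipolar aprotic solvent.

Step 5
Reactants: 8 oct-7-yn-1-ylbenzene
Product: 11 (2E)-3-methyl-9-phenylnon-2-en-1-ol, via alkenyldimethylalane 9 (not isolated), via lithium alkenylalanate 10 (not isolated)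
Conditions: Me3Al (2 equiv), Cp2ZrCl2 (0.2 equiv), CH2Cl2, 0 °C → rt; n-BuLi, THF, −78 °C; (CH2O)n, → rt; aq HCl
Reagents that add atoms: trimethylaluminium C[Al](C)C; formaldehyde (from paraformaldehyde) C=O
Why: Negishi zirconium-catalysed carboalumination adds CH3 and Al syn across the terminal alkyne with Al on the terminal carbon, which fixes the E trisubstituted alkene, and the derived alanate adds to formaldehyde with retention of geometry.

Step 6
Reactants: 11 (2E)-3-methyl-9-phenylnon-2-en-1-ol
Product: 12 [(7E)-9-bromo-7-methylnon-7-en-1-yl]benzene
Conditions: PBr3 (0.4 equiv), Et2O, 0 °C; used without chromatography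
Reagents that add atoms: phosphorus tribromide BrP(Br)Br
Why: SN2 bromination of a primary allylic alcohol with PBr3 at 0 °C, which for geraniol-type alcohols is known to keep both the position and the geometry of the double bond.

Step 7
Reactants: 6 3,4-dimethoxy-5-methyl-2H-pyran-2-one; 12 [(7E)-9-bromo-7-methylnon-7-en-1-yl]benzene
Product: 14 lehualide E, via pyron-6-ylzinc chloride 13 (not isolated)
Conditions: TMPZnCl·LiCl (1.1 equiv), THF, 25 °C; then 12, Pd(PPh3)4 (5 mol %), 0 → 25 °C
Reagents that add atoms: none
Why: Proposed new method: TMPZnCl·LiCl should remove C6–H of 6, the only ring C–H and an sp2 C–H acidified by the adjacent acyloxy-type O1 and the electron-poor dienoate ring, to give the covalent zinc species 13, while the C5–CH3 is cross-conjugated to the C2 carbonyl and so not vinylogously acidic, and the hindered amide cannot add to C2 or C6. Zerovalent palladium then ionises 12 to an η3-allyl complex, 13 transmetalates, and reductive elimination at the unhindered CH2 terminus forms the C6–C1′ bond (Negishi alkenyl–allyl coupling to a 1,4-diene). The closest known reactions are the zincation of chromones at C2 and of N-protected 2-pyridones at C6 with TMP–zinc bases followed by Negishi coupling, and the palladium-catalysed coupling of alkenyl- and arylzinc reagents with geranyl-type halides; the new element is metalation of a 2-pyrone at C6. No ring is closed and no stereocentre is formed, and the E geometry of 12 should persist because syn/anti exchange of the allyl ligand would need a σ-bond from palladium to the fully substituted C3′, which should be slow at or below 25 °C. Zinc rather than lithium is chosen so that the carbon–metal bond is too covalent for α-elimination of the ring carboxylate (ring opening through an alkylidene carbene) or for attack on a second pyrone. About one equivalent of base is used and only the free hindered amine remains at the end, so the doubly activated C1′ methylene of 14 should not be deprotonated and the skipped diene should not move into conjugation.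

**Compound list**
1 | methyl methoxyacetate | COCC(=O)OC | starting material
2 | propionyl chloride | CCC(=O)Cl | starting material
3 | methyl 2-methoxy-3-oxopentanoate (racemic) | CCC(=O)C(OC)C(=O)OC | intermediate
4 | methyl 2-methoxy-4-methyl-3,5-dioxopentanoate (tautomer and diastereomer mixture, not isolated) | COC(=O)C(OC)C(=O)C(C)C=O | intermediate
5 | 4-hydroxy-3-methoxy-5-methyl-2H-pyran-2-one | COc1c(O)c(C)coc1=O | intermediate
6 | 3,4-dimethoxy-5-methyl-2H-pyran-2-one | COc1c(C)coc(=O)c1OC | intermediate
7 | (6-bromohexyl)benzene | BrCCCCCCc1ccccc1 | starting material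
8 | oct-7-yn-1-ylbenzene | C#CCCCCCCc1ccccc1 | intermediate
9 | dimethyl[(1E)-2-methyl-8-phenyloct-1-en-1-yl]alane (not isolated) | C[Al](C)/C=C(\C)CCCCCCc1ccccc1 | intermediate
10 | lithium butyl(dimethyl)[(1E)-2-methyl-8-phenyloct-1-en-1-yl]alanate (not isolated) | [Li+].CCCC[Al-](C)(C)/C=C(\C)CCCCCCc1ccccc1 | intermediate
11 | (2E)-3-methyl-9-phenylnon-2-en-1-ol | OC/C=C(\C)CCCCCCc1ccccc1 | intermediate
12 | [(7E)-9-bromo-7-methylnon-7-en-1-yl]benzene | BrC/C=C(\C)CCCCCCc1ccccc1 | intermediate
13 | (3,4-dimethoxy-5-methyl-2-oxo-2H-pyran-6-yl)zinc chloride (not isolated) | COc1c(C)c([Zn]Cl)oc(=O)c1OC | intermediate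
14 | lehualide E, 3,4-dimethoxy-5-methyl-6-[(2E)-3-methyl-9-phenylnon-2-en-1-yl]-2H-pyran-2-one | COc1c(C)c(C/C=C(\C)CCCCCCc2ccccc2)oc(=O)c1OC | target

**Totals**
Total step count: 7. Longest linear sequence: 4 steps (steps 4, 5, 6, 7; the pyrone branch, steps 1, 2, 3, 7, is equally long).

**Steps most likely to fail**

First, step 7 (Proposed new method).
- Zincation may be too slow.
- The metalated ring may open by α-elimination.
- The allyl group may couple at its substituted terminus, or its geometry may erode.
- The skipped diene may drift into conjugation.

The fallback uses known chemistry and moves the union one bond outward. It sets out from 3 and from alkenylalane 9 and comes back at 14. The LiN(iPr)2 dianion of 3 is acylated with 2-chloro-N-methoxy-N-methylacetamide to methyl 6-chloro-2-methoxy-4-methyl-3,5-dioxohexanoate F1. Catalytic acid closes F1 to 6-(chloromethyl)-4-hydroxy-3-methoxy-5-methyl-2H-pyran-2-one F2. Me2SO4 and K2CO3 convert F2 to 6-(chloromethyl)-3,4-dimethoxy-5-methyl-2H-pyran-2-one F3. F3 is then coupled with 9 under Pd(PPh3)4 catalysis (Negishi coupling of an alkenylalane with a benzylic-type chloride, with retention of alkene geometry) to give 14.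

Second, step 2.
- Proton transfer may quench the dianion.
- A second acylation may occur.
- The formyl group may be lost again by retro-Claisen cleavage before the ring closes.

The fallback avoids anions altogether. It sets out from 3 and comes back at 5. Condensation of 3 with tBuOCH(NMe2)2 in hot toluene takes place at the only CH2 able to form an enaminone. This gives methyl (4E)-5-(dimethylamino)-2-methoxy-4-methyl-3-oxopent-4-enoate F4. Aqueous HCl in THF then hydrolyses the enaminone and lets the liberated enol lactonise to 5.

Third, step 3.
- The ambident pyronate may be methylated at the C2 carbonyl oxygen instead of the C4 oxygen.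

The fallback reverses the polarity at C4. It sets out from 5 and comes back at 6. POCl3 converts 5 to 4-chloro-3-methoxy-5-methyl-2H-pyran-2-one F5. NaOMe in MeOH at 0 °C then replaces chloride by addition–elimination at C4, a path that can deliver the methoxy group only to C4.

**Further compounds**
F1 | step 7 | methyl 6-chloro-2-methoxy-4-methyl-3,5-dioxohexanoate | COC(=O)C(OC)C(=O)C(C)C(=O)CCl
F2 | step 7 | 6-(chloromethyl)-4-hydroxy-3-methoxy-5-methyl-2H-pyran-2-one | COc1c(O)c(C)c(CCl)oc1=O
F3 | step 7 | 6-(chloromethyl)-3,4-dimethoxy-5-methyl-2H-pyran-2-one | COc1c(C)c(CCl)oc(=O)c1OC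
F4 | step 2 | methyl (4E)-5-(dimethylamino)-2-methoxy-4-methyl-3-oxopent-4-enoate | COC(=O)C(OC)C(=O)/C(C)=C/N(C)C
F5 | step 3 | 4-chloro-3-methoxy-5-methyl-2H-pyran-2-one | COc1c(Cl)c(C)coc1=O
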